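## The problem

Target 34 (C48H34O28) is an achiral chain of eight benzene rings (A to H) joined by seven diaryl ether oxygens and carrying 21 free hydroxyls; there is no stereocentre, so the task is the seven C–O bonds and the placing of 28 oxygens. Ring A is a 2,4,6-trihydroxyphenoxy cap, rings B, D and F are 3,5-dihydroxy-1,4-phenylenedioxy units, rings C, E and G are 3,4,5-trihydroxy-1,2-phenylenedioxy units and ring H is a 3,4,5-trihydroxyphenyl cap; ring A is numbered from its ether carbon and every later ring from the carbon (C1) that holds the oxygen coming from the ring before it. Every ether oxygen is bound on one side to a carbon flanked by two oxygenated carbons (C1 of A, C4 of B, D and F, C6 of C, E and G), and in the bonds B–C, D–E and F–G the partner carbon (C1 of C, E and G) has a further ortho oxygen at C6. All rings carry four or five oxygens, so the aryl halides are poor electrophiles and the phenols are crowded and easily oxidised; copper coupling is weakest exactly here and worsens as the chain grows. In rings C, E and G five contiguous oxygens must be told apart: two ethers to different neighbours and three hydroxyls. The pyrogallol and hydroxyhydroquinone motifs make 34 sensitive to air and base, so it can only be released in a last, neutral, non-oxidative step. Two features help: the pairs B–C, D–E and F–G are the same diaryl ether, so one monomer can serve three times, and in rings B, D, F and H the carbon C1 has hydrogen on both neighbours (C2, C6) and oxygen on C3 and C5; the triad O–C1, H–C2, O–C3 is what addition of an O–H bond across the C1≡C2 bond of a 3-alkoxybenzyne leaves, the C3 oxygen steering the nucleophile to C1. C1 of rings C, E and G lies between C2–H and the oxygenated C6, so an aryne there would have oxygen on both flanks and no bias; that bond needs another method and is best made once, on small pieces.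

## Retrosynthesis

**34 ⇐ 33.** The 21 benzylic C–O bonds are cut. Benzyl is preferred to methyl because hydrogenolysis is neutral and reductive and leaves only toluene, whereas 21 demethylations with boron halides would be much rougher on a product of this sensitivity. The forward step must be complete and leave the diaryl ethers alone.

**33 ⇐ 31 + 24; 31 ⇐ 30 ⇐ 29 + 17; 29 ⇐ 28 ⇐ 27 + 17; 27 ⇐ 26 ⇐ 4 + 17.** The four O–C1 bonds of rings H, F, D and B are cut, each into a crowded phenol and an aryne (32 from 24, 25 from 17). The neighbouring bonds (O–C1 of rings G, E and C) are the worse cut: they would need an aryne with oxygen on both flanks, or a metal coupling of two ortho-oxygenated partners on a growing chain. The gain is large, since the whole chain comes from phenol 4, three copies of one monomer 17 and the cap 24. The forward reaction must bring a 2,6-dioxygenated phenoxide to C1 only, through oxygen only, at room temperature. The methoxymethyl ether on O6 of the pentaoxygenated ring of 17 must survive and then be removed by acid to free the next nucleophile (26 → 27, 28 → 29, 30 → 31).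

**17 ⇐ 14 ⇐ 13 ⇐ 12.** The C–Si and O–S bonds on the former hydroquinone ring are cut. The 2-(trimethylsilyl)aryl triflate comes from ortho-bromophenol 14 by O-silylation, bromine–lithium exchange, retro-Brook shift and triflation. The bromine is placed ortho to the only free hydroxyl of 13, and 13 is freed from allyl ether 12. The lithium chemistry must tolerate five benzyl ethers and the acetal at −78 °C.

**12 ⇐ 5 + 11.** The O–C1 bond of the pentaoxygenated ring is cut; this is the tri-ortho-substituted ether that no biased aryne can deliver. Placed inside the monomer, it is formed once, between a simple phenol and a simple aryl iodide, by Ullmann coupling, and not three times on a growing chain. The copper coupling must join 2,6-dibenzyloxyphenol 5 and ortho-alkoxy iodide 11.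

**4 and 5 ⇐ 3 ⇐ 2 ⇐ 1.** Ring A phenol 4 and the ring B/D/F block 5 come from the same hydroquinone 3 and differ only in the alkyl halide. The hydroxyl flanked by two hydrogens is both more acidic and less hindered, so mono-alkylation leaves the crowded hydroxyl free, as both later roles need. Hydroquinone 3 comes from quinone 2, made by para-oxidation of 1.

**11 ⇐ 10 ⇐ 9 ⇐ 7 ⇐ 6 and 24 ⇐ 21 ⇐ 20 ⇐ 18.** Phenols 9 and 20 come from benzaldehydes 7 and 18 by Dakin-type oxidation, and the halogen is then put ortho to the new hydroxyl. For rings C, E and G, three oxygens come from 6, the fourth (O6) replaces the formyl group, and the fifth (O1) arrives in the Ullmann step, so the five oxygens are distinguished by their origin.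

## Roads not taken

Alternative 1: ring-by-ring Ullmann synthesis, the route most would draw first. Each ether is cut into a crowded phenol and an aryl bromide. For example, 4 with 5-bromo-1,3-bis(benzyloxy)-2-(methoxymethoxy)benzene A1 would give diaryl ether A2, followed by acetal cleavage and the next copper coupling. The forward key step is a copper coupling at 90–130 °C, run seven times with six unmaskings on one linear chain. The aryl halides are electron-rich, and the hardest couplings (both partners ortho-oxygenated) fall three times on the largest substrates. The chosen plan has one copper coupling, on small pieces, and joins fragments at room temperature with no metal.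

Alternative 2: a formyl relay. Each ether carbon lies para or ortho to an oxygen, so each ring could enter as a fluorobenzaldehyde: 2,6-bis(benzyloxy)-4-fluorobenzaldehyde A3 for rings B, D, F and H, and 2,3,4-tris(benzyloxy)-6-fluorobenzaldehyde A4 for rings C, E and G. The forward key step is nucleophilic aromatic substitution followed by Dakin oxidation, which turns the activating formyl group into the next nucleophilic hydroxyl without protecting groups. The weak point is A4: its fluoride is para to a benzyloxy group and only ortho-activated, and it would have to be displaced three times by a crowded, oxidisable phenoxide of growing size in hot dipolar solvent. The relay is also fourteen linear operations on the chain, against eight in the chosen plan.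

Alternative 3: build rings C, E and G from a four-membered ring. The cut removes the whole pentaoxygenated ring. The ethynyl ether A5 of phenol 5 would be lithiated and added to dibenzyl squarate A6 to give cyclobutenone A7. The forward key step is the Moore rearrangement of A7 (thermal opening of the four-membered ring and closure to a six-membered ring) to aryloxyquinone A8. This turns the most hindered diaryl ether into an enol ether and draws four oxygenated carbons from one cheap ring. It costs five or six operations per ring: two to reach A5, then addition, thermolysis, reduction of A8, and differentiation of the two hydroxyls that the reduction frees. The Ullmann union 5 + 11 → 12 reaches the same dimer in one step, so the chosen plan is shorter.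

Key step: step 16

Assumption: the structure has no stereogenic element, and 3,5-bis(benzyloxy)phenol 1, 2,3,4-trihydroxybenzaldehyde 6 and 3,4,5-tris(benzyloxy)benzaldehyde 18 are taken as purchased.

Remark: with fluoride, 17 gives the same aryne 25 each time it is used (steps 16, 18 and 20); 25 is entered as an in-flask intermediate at step 16, where it first forms.

## Steps

Step 1
Reactants: 1 3,5-bis(benzyloxy)phenol
Product: 2 2,6-bis(benzyloxy)-1,4-benzoquinone
Conditions: (KSO3)2NO (2.2 equiv), KH2PO4, acetone/H2O, rt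
Reagents that add atoms: potassium nitrosodisulfonate, [K+].[K+].[O-]S(=O)(=O)N([O])S(=O)(=O)[O-]
Why: Teuber oxidation: the phenoxyl radical is trapped at the free para carbon by a second nitroxyl and loses imidodisulfonate to give the para-quinone; C4, between the two benzyloxy groups, is the most electron-rich free position.

Step 2
Reactants: 2 2,6-bis(benzyloxy)-1,4-benzoquinone
Product: 3 2,6-bis(benzyloxy)benzene-1,4-diol
Conditions: Na2S2O4, EtOAc/H2O, rt, argon
Reagents that add atoms: none
Why: Dithionite reduction of a quinone to its hydroquinone; the product should be used at once because it reoxidises in air.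

Step 3
Reactants: 3 2,6-bis(benzyloxy)benzene-1,4-diol
Product: 4 2,4,6-tris(benzyloxy)phenol
Conditions: BnBr (1.0 equiv), K2CO3 (1.1 equiv), DMF, 0 °C to rt, argon
Reagents that add atoms: benzyl bromide, BrCc1ccccc1
Why: Williamson etherification of the monoanion; the hydroxyl at C4 (two ortho hydrogens, two meta benzyloxy groups) is more acidic and less hindered than the one between the two benzyloxy groups, so the crowded hydroxyl should stay free.

Step 4
Reactants: 3 2,6-bis(benzyloxy)benzene-1,4-diol
Product: 5 4-(allyloxy)-2,6-bis(benzyloxy)phenol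
Conditions: allyl bromide (1.0 equiv), K2CO3 (1.1 equiv), DMF, 0 °C to rt, argon
Reagents that add atoms: allyl bromide, C=CCBr
Why: Same selective Williamson etherification as step 3; the allyl group marks the oxygen that later becomes the triflate and is removable beside benzyl and methoxymethyl ethers.

Step 5
Reactants: 6 2,3,4-trihydroxybenzaldehyde
Product: 7 2,3,4-tris(benzyloxy)benzaldehyde
Conditions: BnBr (3.5 equiv), K2CO3, DMF, 70 °C
Reagents that add atoms: benzyl bromide, BrCc1ccccc1
Why: Exhaustive Williamson etherification; warming is needed for the hydrogen-bonded 2-hydroxyl.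

Step 6
Reactants: 7 2,3,4-tris(benzyloxy)benzaldehyde
Product: 9 2,3,4-tris(benzyloxy)phenol, via aryl formate 8 (not isolated)
Conditions: mCPBA, CH2Cl2, 0 °C to rt; then K2CO3 (cat.), MeOH, rt
Reagents that add atoms: 3-chloroperbenzoic acid, OOC(=O)c1cccc(Cl)c1
Why: Baeyer–Villiger (Dakin-type) oxidation; the ortho and para benzyloxy groups make the aryl group migrate in preference to hydride, and the formate is methanolysed in the same flask.

Step 7
Reactants: 9 2,3,4-tris(benzyloxy)phenol
Product: 10 2,3,4-tris(benzyloxy)-6-iodophenol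
Conditions: NIS (1.0 equiv), MeCN, 0 °C
Reagents that add atoms: N-iodosuccinimide, O=C1CCC(=O)N1I
Why: Electrophilic iodination directed by the free hydroxyl; its para position is blocked, and C6 (ortho to OH, para to a benzyloxy group) is more activated than C5, which has only ether donors.

Step 8
Reactants: 10 2,3,4-tris(benzyloxy)-6-iodophenol
Product: 11 1,2,3-tris(benzyloxy)-5-iodo-4-(methoxymethoxy)benzene
Conditions: MOMCl, i-Pr2NEt, CH2Cl2, 0 °C to rt
Reagents that add atoms: chloromethyl methyl ether, COCCl
Why: Acetal protection of the phenol that will later be the chain-extending nucleophile; the acetal is stable to base, organolithium and fluoride and is cleaved by mild acid beside benzyl ethers.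

Step 9
Reactants: 5 4-(allyloxy)-2,6-bis(benzyloxy)phenol; 11 1,2,3-tris(benzyloxy)-5-iodo-4-(methoxymethoxy)benzene
Product: 12 5-(allyloxy)-1,3-bis(benzyloxy)-2-[3,4,5-tris(benzyloxy)-2-(methoxymethoxy)phenoxy]benzene
Conditions: CuI (10 mol %), picolinic acid (20 mol %), K3PO4, DMSO, 90 °C, argon
Reagents that add atoms: none
Why: Ullmann diaryl ether synthesis with monovalent copper and an N,O-chelating ligand, the variant suited to ortho-substituted partners; the iodide is the only carbon–halogen bond present, and allyl, benzyl and acetal groups tolerate phosphate at this temperature.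

Step 10
Reactants: 12 5-(allyloxy)-1,3-bis(benzyloxy)-2-[3,4,5-tris(benzyloxy)-2-(methoxymethoxy)phenoxy]benzene
Product: 13 3,5-bis(benzyloxy)-4-[3,4,5-tris(benzyloxy)-2-(methoxymethoxy)phenoxy]phenol
Conditions: Pd(PPh3)4 (5 mol %), morpholine, THF, rt
Reagents that add atoms: none
Why: Tsuji–Trost deallylation: zerovalent palladium ionises the allyl aryl ether and morpholine captures the allyl fragment; no other group in 12 reacts.

Step 11
Reactants: 13 3,5-bis(benzyloxy)-4-[3,4,5-tris(benzyloxy)-2-(methoxymethoxy)phenoxy]phenol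
Product: 14 2-bromo-3,5-bis(benzyloxy)-4-[3,4,5-tris(benzyloxy)-2-(methoxymethoxy)phenoxy]phenol
Conditions: NBS (1.0 equiv), CH2Cl2, −78 to 0 °C
Reagents that add atoms: N-bromosuccinimide, O=C1CCC(=O)N1Br
Why: Electrophilic bromination ortho to the only free hydroxyl (the two ortho positions are equivalent, the para position is blocked); the lone C–H of the other ring has only ether donors, and one equivalent at low temperature should stop at the monobromide.

Step 12
Reactants: 14 2-bromo-3,5-bis(benzyloxy)-4-[3,4,5-tris(benzyloxy)-2-(methoxymethoxy)phenoxy]phenol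
Product: 17 3,5-bis(benzyloxy)-4-[3,4,5-tris(benzyloxy)-2-(methoxymethoxy)phenoxy]-2-(trimethylsilyl)phenyl trifluoromethanesulfonate, via silyl ether 15 (not isolated), via lithium phenoxide 16 (not isolated)
Conditions: HMDS, THF, 65 °C, then evaporation; n-BuLi, THF, −78 °C; Tf2O, −78 °C
Reagents that add atoms: hexamethyldisilazane, C[Si](C)(C)N[Si](C)(C)C; trifluoromethanesulfonic anhydride, O=S(=O)(OS(=O)(=O)C(F)(F)F)C(F)(F)F
Why: Standard route to 2-silylaryl triflates: bromine–lithium exchange at −78 °C is faster than any deprotonation, the aryllithium takes the silyl group from the neighbouring oxygen (retro-Brook shift), and the resulting phenoxide is triflated.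

Step 13
Reactants: 18 3,4,5-tris(benzyloxy)benzaldehyde
Product: 20 3,4,5-tris(benzyloxy)phenol, via aryl formate 19 (not isolated)
Conditions: mCPBA, CH2Cl2, 0 °C to rt; then K2CO3 (cat.), MeOH, rt
Reagents that add atoms: 3-chloroperbenzoic acid, OOC(=O)c1cccc(Cl)c1
Why: Baeyer–Villiger (Dakin-type) oxidation; the para benzyloxy group secures aryl migration.

Step 14
Reactants: 20 3,4,5-tris(benzyloxy)phenol
Product: 21 2-bromo-3,4,5-tris(benzyloxy)phenol
Conditions: NBS (1.0 equiv), CH2Cl2, −78 to 0 °C
Reagents that add atoms: N-bromosuccinimide, O=C1CCC(=O)N1Br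
Why: Bromination ortho to the hydroxyl; the two ortho positions are equivalent and the para position is substituted.

Step 15
Reactants: 21 2-bromo-3,4,5-tris(benzyloxy)phenol
Product: 24 3,4,5-tris(benzyloxy)-2-(trimethylsilyl)phenyl trifluoromethanesulfonate, via silyl ether 22 (not isolated), via lithium phenoxide 23 (not isolated)
Conditions: HMDS, THF, 65 °C, then evaporation; n-BuLi, THF, −78 °C; Tf2O, −78 °C
Reagents that add atoms: hexamethyldisilazane, C[Si](C)(C)N[Si](C)(C)C; trifluoromethanesulfonic anhydride, O=S(=O)(OS(=O)(=O)C(F)(F)F)C(F)(F)F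
Why: Same O-silylation, bromine–lithium exchange, retro-Brook shift and triflation as step 12.

Step 16
Reactants: 4 2,4,6-tris(benzyloxy)phenol; 17 3,5-bis(benzyloxy)-4-[3,4,5-tris(benzyloxy)-2-(methoxymethoxy)phenoxy]-2-(trimethylsilyl)phenyl trifluoromethanesulfonate (1.3 equiv)
Product: 26 1,3-bis(benzyloxy)-2-[3,4,5-tris(benzyloxy)-2-(methoxymethoxy)phenoxy]-5-[2,4,6-tris(benzyloxy)phenoxy]benzene (rings A–C), via aryne 25 (not isolated)
Conditions: CsF (3 equiv), MeCN/toluene 3:1, rt
Reagents that add atoms: none
Why: Fluoride removes the silyl group of 17 and triflate leaves, giving aryne 25 with its triple bond between C1 and C2 of the future ring B. The caesium phenoxide of 4 adds to C1 and the aryl anion at C2 is protonated by more phenol or by the solvent, so the aryne is inserted into the O–H bond. The closest known reactions are the fluoride-induced O-arylation of phenols, 2,6-disubstituted ones included, by 2-(trimethylsilyl)aryl triflates, and the addition of nucleophiles to 3-methoxybenzyne at the carbon meta to the methoxy group. No ring is closed and no stereocentre is formed. The regiochemistry needed (oxygen at C1, hydrogen at C2) is secured by the C3 benzyloxy group, which withdraws inductively, makes C1 the more electrophilic carbon and stabilises the negative charge that develops at C2 beside it. Sterics agree, since C1 has a hydrogen neighbour and C2 a benzyloxy neighbour. Attack through oxygen and not carbon is secured by 4 itself, whose ortho and para carbons are all substituted. The aryne is electrophilic whatever its substituents, so the electron-rich character that hampers metal coupling does not matter, and benzyl ethers, the acetal and the existing diaryl ether are inert to CsF at room temperature.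

Step 17
Reactants: 26 rings A–C methoxymethyl ether
Product: 27 2,3,4-tris(benzyloxy)-6-{2,6-bis(benzyloxy)-4-[2,4,6-tris(benzyloxy)phenoxy]phenoxy}phenol (rings A–C phenol)
Conditions: conc. HCl (cat.), MeOH/THF, 45 °C
Reagents that add atoms: none
Why: Acid-catalysed transacetalisation of the aryl methoxymethyl ether to methanol; benzyl and diaryl ethers are stable to dilute acid, and the freed hydroxyl at C6 of ring C is the next nucleophile.

Step 18
Reactants: 27 rings A–C phenol; 17 3,5-bis(benzyloxy)-4-[3,4,5-tris(benzyloxy)-2-(methoxymethoxy)phenoxy]-2-(trimethylsilyl)phenyl trifluoromethanesulfonate (1.3 equiv)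
Product: 28 rings A–E pentamer carrying 13 benzyl ethers and a methoxymethyl ether on O6 of ring E
Conditions: CsF (3 equiv), MeCN/toluene 3:1, rt
Reagents that add atoms: none
Why: Same aryne insertion into the O–H bond as step 16: fluoride turns 17 once more into aryne 25, whose C3 benzyloxy group steers the phenoxide of 27 to C1 of the new ring D. The phenoxide of 27 has both ortho carbons and the para carbon substituted, so only O-arylation is open.

Step 19
Reactants: 28 rings A–E methoxymethyl ether
Product: 29 rings A–E pentamer with free hydroxyl at C6 of ring E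
Conditions: conc. HCl (cat.), MeOH/THF, 45 °C
Reagents that add atoms: none
Why: Acid-catalysed acetal cleavage as in step 17.

Step 20
Reactants: 29 rings A–E phenol; 17 3,5-bis(benzyloxy)-4-[3,4,5-tris(benzyloxy)-2-(methoxymethoxy)phenoxy]-2-(trimethylsilyl)phenyl trifluoromethanesulfonate (1.3 equiv)
Product: 30 rings A–G heptamer carrying 18 benzyl ethers and a methoxymethyl ether on O6 of ring G
Conditions: CsF (3 equiv), MeCN/toluene 3:1, rt to 40 °C
Reagents that add atoms: none
Why: Third use of the aryne insertion of step 16: 17 again gives aryne 25 with fluoride, and the C3 benzyloxy group steers the phenoxide of 29 to C1 of the new ring F.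

Step 21
Reactants: 30 rings A–G methoxymethyl ether
Product: 31 rings A–G heptamer with free hydroxyl at C6 of ring G
Conditions: conc. HCl (cat.), MeOH/THF, 45 °C
Reagents that add atoms: none
Why: Acid-catalysed acetal cleavage as in step 17.

Step 22
Reactants: 31 rings A–G phenol; 24 3,4,5-tris(benzyloxy)-2-(trimethylsilyl)phenyl trifluoromethanesulfonate (1.5 equiv)
Product: 33 henicosabenzyl ether of the target (rings A–H), via aryne 32 (not isolated)
Conditions: CsF (3 equiv), MeCN/toluene 3:1, rt to 40 °C
Reagents that add atoms: none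
Why: Aryne insertion into the O–H bond as in step 16; 3,4,5-tris(benzyloxy)benzyne 32 is attacked at the carbon meta to its flanking benzyloxy group, which gives ring H with hydrogen on both sides of the ether carbon.

Step 23
Reactants: 33 henicosabenzyl ether of the target
Product: 34 CNP0206369.0
Conditions: H2 (1–4 atm), Pd(OH)2 on carbon, THF/MeOH with 1 % AcOH, rt; filtration and evaporation under argon
Reagents that add atoms: none
Why: Hydrogenolysis of all 21 benzyl aryl ethers; neutral and reductive, it leaves the diaryl ethers and rings intact and gives only toluene beside the air-sensitive polyphenol.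

## Compound list

1 | 3,5-bis(benzyloxy)phenol | Oc1cc(OCc9ccccc9)cc(OCc9ccccc9)c1 | starting material
2 | 2,6-bis(benzyloxy)-1,4-benzoquinone | O=C1C=C(OCc9ccccc9)C(=O)C(OCc9ccccc9)=C1 | intermediate
3 | 2,6-bis(benzyloxy)benzene-1,4-diol | Oc1cc(OCc9ccccc9)c(O)c(OCc9ccccc9)c1 | intermediate
4 | 2,4,6-tris(benzyloxy)phenol | Oc1c(OCc9ccccc9)cc(OCc9ccccc9)cc1OCc9ccccc9 | intermediate
5 | 4-(allyloxy)-2,6-bis(benzyloxy)phenol | Oc1c(OCc9ccccc9)cc(OCC=C)cc1OCc9ccccc9 | intermediate
6 | 2,3,4-trihydroxybenzaldehyde | O=Cc1ccc(O)c(O)c1O | starting material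
7 | 2,3,4-tris(benzyloxy)benzaldehyde | O=Cc1ccc(OCc9ccccc9)c(OCc9ccccc9)c1OCc9ccccc9 | intermediate
8 | 2,3,4-tris(benzyloxy)phenyl formate (formed in the flask) | O=COc1ccc(OCc9ccccc9)c(OCc9ccccc9)c1OCc9ccccc9 | intermediate
9 | 2,3,4-tris(benzyloxy)phenol | Oc1ccc(OCc9ccccc9)c(OCc9ccccc9)c1OCc9ccccc9 | intermediate
10 | 2,3,4-tris(benzyloxy)-6-iodophenol | Oc1c(I)cc(OCc9ccccc9)c(OCc9ccccc9)c1OCc9ccccc9 | intermediate
11 | 1,2,3-tris(benzyloxy)-5-iodo-4-(methoxymethoxy)benzene | COCOc1c(I)cc(OCc9ccccc9)c(OCc9ccccc9)c1OCc9ccccc9 | intermediate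
12 | 5-(allyloxy)-1,3-bis(benzyloxy)-2-[3,4,5-tris(benzyloxy)-2-(methoxymethoxy)phenoxy]benzene | C=CCOc1cc(OCc9ccccc9)c(Oc2cc(OCc9ccccc9)c(OCc9ccccc9)c(OCc9ccccc9)c2OCOC)c(OCc9ccccc9)c1 | intermediate
13 | 3,5-bis(benzyloxy)-4-[3,4,5-tris(benzyloxy)-2-(methoxymethoxy)phenoxy]phenol | Oc1cc(OCc9ccccc9)c(Oc2cc(OCc9ccccc9)c(OCc9ccccc9)c(OCc9ccccc9)c2OCOC)c(OCc9ccccc9)c1 | intermediate
14 | 2-bromo-3,5-bis(benzyloxy)-4-[3,4,5-tris(benzyloxy)-2-(methoxymethoxy)phenoxy]phenol | Oc1cc(OCc9ccccc9)c(Oc2cc(OCc9ccccc9)c(OCc9ccccc9)c(OCc9ccccc9)c2OCOC)c(OCc9ccccc9)c1Br | intermediate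
15 | trimethylsilyl ether of 14 (formed in the flask) | C[Si](C)(C)Oc1cc(OCc9ccccc9)c(Oc2cc(OCc9ccccc9)c(OCc9ccccc9)c(OCc9ccccc9)c2OCOC)c(OCc9ccccc9)c1Br | intermediate
16 | lithium 3,5-bis(benzyloxy)-4-[3,4,5-tris(benzyloxy)-2-(methoxymethoxy)phenoxy]-2-(trimethylsilyl)phenoxide (formed in the flask) | [Li+].[O-]c1cc(OCc9ccccc9)c(Oc2cc(OCc9ccccc9)c(OCc9ccccc9)c(OCc9ccccc9)c2OCOC)c(OCc9ccccc9)c1[Si](C)(C)C | intermediate
17 | 3,5-bis(benzyloxy)-4-[3,4,5-tris(benzyloxy)-2-(methoxymethoxy)phenoxy]-2-(trimethylsilyl)phenyl trifluoromethanesulfonate | FC(F)(F)S(=O)(=O)Oc1cc(OCc9ccccc9)c(Oc2cc(OCc9ccccc9)c(OCc9ccccc9)c(OCc9ccccc9)c2OCOC)c(OCc9ccccc9)c1[Si](C)(C)C | intermediate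
18 | 3,4,5-tris(benzyloxy)benzaldehyde | O=Cc1cc(OCc9ccccc9)c(OCc9ccccc9)c(OCc9ccccc9)c1 | starting material
19 | 3,4,5-tris(benzyloxy)phenyl formate (formed in the flask) | O=COc1cc(OCc9ccccc9)c(OCc9ccccc9)c(OCc9ccccc9)c1 | intermediate
20 | 3,4,5-tris(benzyloxy)phenol | Oc1cc(OCc9ccccc9)c(OCc9ccccc9)c(OCc9ccccc9)c1 | intermediate
21 | 2-bromo-3,4,5-tris(benzyloxy)phenol | Oc1cc(OCc9ccccc9)c(OCc9ccccc9)c(OCc9ccccc9)c1Br | intermediate
22 | [2-bromo-3,4,5-tris(benzyloxy)phenoxy]trimethylsilane (formed in the flask) | C[Si](C)(C)Oc1cc(OCc9ccccc9)c(OCc9ccccc9)c(OCc9ccccc9)c1Br | intermediate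
23 | lithium 3,4,5-tris(benzyloxy)-2-(trimethylsilyl)phenoxide (formed in the flask) | [Li+].[O-]c1cc(OCc9ccccc9)c(OCc9ccccc9)c(OCc9ccccc9)c1[Si](C)(C)C | intermediate
24 | 3,4,5-tris(benzyloxy)-2-(trimethylsilyl)phenyl trifluoromethanesulfonate | FC(F)(F)S(=O)(=O)Oc1cc(OCc9ccccc9)c(OCc9ccccc9)c(OCc9ccccc9)c1[Si](C)(C)C | intermediate
25 | 1,2-didehydro-3,5-bis(benzyloxy)-4-[3,4,5-tris(benzyloxy)-2-(methoxymethoxy)phenoxy]benzene, the aryne of 17 (formed in the flask) | C1#CC(OCc9ccccc9)=C(Oc2cc(OCc9ccccc9)c(OCc9ccccc9)c(OCc9ccccc9)c2OCOC)C(OCc9ccccc9)=C1 | intermediate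
26 | 1,3-bis(benzyloxy)-2-[3,4,5-tris(benzyloxy)-2-(methoxymethoxy)phenoxy]-5-[2,4,6-tris(benzyloxy)phenoxy]benzene (rings A–C, 8 benzyl ethers, methoxymethyl ether on O6 of ring C) | C(c9ccccc9)Oc1cc(OCc9ccccc9)c(Oc2cc(OCc9ccccc9)c(Oc3cc(OCc9ccccc9)c(OCc9ccccc9)c(OCc9ccccc9)c3OCOC)c(OCc9ccccc9)c2)c(OCc9ccccc9)c1 | intermediate
27 | 2,3,4-tris(benzyloxy)-6-{2,6-bis(benzyloxy)-4-[2,4,6-tris(benzyloxy)phenoxy]phenoxy}phenol (rings A–C, free hydroxyl at C6 of ring C) | C(c9ccccc9)Oc1cc(OCc9ccccc9)c(Oc2cc(OCc9ccccc9)c(Oc3cc(OCc9ccccc9)c(OCc9ccccc9)c(OCc9ccccc9)c3O)c(OCc9ccccc9)c2)c(OCc9ccccc9)c1 | intermediate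
28 | rings A–E pentamer, 13 benzyl ethers, methoxymethyl ether on O6 of ring E | C(c9ccccc9)Oc1cc(OCc9ccccc9)c(Oc2cc(OCc9ccccc9)c(Oc3cc(OCc9ccccc9)c(OCc9ccccc9)c(OCc9ccccc9)c3Oc3cc(OCc9ccccc9)c(Oc4cc(OCc9ccccc9)c(OCc9ccccc9)c(OCc9ccccc9)c4OCOC)c(OCc9ccccc9)c3)c(OCc9ccccc9)c2)c(OCc9ccccc9)c1 | intermediate
29 | rings A–E pentamer, 13 benzyl ethers, free hydroxyl at C6 of ring E | C(c9ccccc9)Oc1cc(OCc9ccccc9)c(Oc2cc(OCc9ccccc9)c(Oc3cc(OCc9ccccc9)c(OCc9ccccc9)c(OCc9ccccc9)c3Oc3cc(OCc9ccccc9)c(Oc4cc(OCc9ccccc9)c(OCc9ccccc9)c(OCc9ccccc9)c4O)c(OCc9ccccc9)c3)c(OCc9ccccc9)c2)c(OCc9ccccc9)c1 | intermediate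
30 | rings A–G heptamer, 18 benzyl ethers, methoxymethyl ether on O6 of ring G | C(c9ccccc9)Oc1cc(OCc9ccccc9)c(Oc2cc(OCc9ccccc9)c(Oc3cc(OCc9ccccc9)c(OCc9ccccc9)c(OCc9ccccc9)c3Oc3cc(OCc9ccccc9)c(Oc4cc(OCc9ccccc9)c(OCc9ccccc9)c(OCc9ccccc9)c4Oc4cc(OCc9ccccc9)c(Oc5cc(OCc9ccccc9)c(OCc9ccccc9)c(OCc9ccccc9)c5OCOC)c(OCc9ccccc9)c4)c(OCc9ccccc9)c3)c(OCc9ccccc9)c2)c(OCc9ccccc9)c1 | intermediate
31 | rings A–G heptamer, 18 benzyl ethers, free hydroxyl at C6 of ring G | C(c9ccccc9)Oc1cc(OCc9ccccc9)c(Oc2cc(OCc9ccccc9)c(Oc3cc(OCc9ccccc9)c(OCc9ccccc9)c(OCc9ccccc9)c3Oc3cc(OCc9ccccc9)c(Oc4cc(OCc9ccccc9)c(OCc9ccccc9)c(OCc9ccccc9)c4Oc4cc(OCc9ccccc9)c(Oc5cc(OCc9ccccc9)c(OCc9ccccc9)c(OCc9ccccc9)c5O)c(OCc9ccccc9)c4)c(OCc9ccccc9)c3)c(OCc9ccccc9)c2)c(OCc9ccccc9)c1 | intermediate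
32 | 1,2-didehydro-3,4,5-tris(benzyloxy)benzene, the aryne of 24 (formed in the flask) | C1#CC(OCc9ccccc9)=C(OCc9ccccc9)C(OCc9ccccc9)=C1 | intermediate
33 | henicosabenzyl ether of the target (rings A–H, all 21 hydroxyls benzylated) | C(c9ccccc9)Oc1cc(OCc9ccccc9)c(Oc2cc(OCc9ccccc9)c(Oc3cc(OCc9ccccc9)c(OCc9ccccc9)c(OCc9ccccc9)c3Oc3cc(OCc9ccccc9)c(Oc4cc(OCc9ccccc9)c(OCc9ccccc9)c(OCc9ccccc9)c4Oc4cc(OCc9ccccc9)c(Oc5cc(OCc9ccccc9)c(OCc9ccccc9)c(OCc9ccccc9)c5Oc5cc(OCc9ccccc9)c(OCc9ccccc9)c(OCc9ccccc9)c5)c(OCc9ccccc9)c4)c(OCc9ccccc9)c3)c(OCc9ccccc9)c2)c(OCc9ccccc9)c1 | intermediate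
34 | CNP0206369.0 | Oc1cc(O)c(Oc2cc(O)c(Oc3cc(O)c(O)c(O)c3Oc3cc(O)c(Oc4cc(O)c(O)c(O)c4Oc4cc(O)c(Oc5cc(O)c(O)c(O)c5Oc5cc(O)c(O)c(O)c5)c(O)c4)c(O)c3)c(O)c2)c(O)c1 | target

## Step count and uncertain steps

Total: 23 steps. Longest linear sequence: 16 steps (6 → 7 → 9 → 10 → 11 → 12 → 13 → 14 → 17 → 26 → 27 → 28 → 29 → 30 → 31 → 33 → 34).

**Step 16 (key step, repeated in steps 18, 20 and 22).** The most likely failure is that oxygen attack by the crowded caesium phenoxide is slower than consumption of the aryne by itself, by fluoride or by the solvent. This becomes more likely as the phenol grows and its solubility in acetonitrile falls. Loss of regiocontrol is the lesser risk. The fallback replaces the aryne by an ipso cross-coupling and sets out from 13. Tf2O and pyridine would give aryl triflate F1. F1 would be coupled with 4 using Pd(OAc)2, 2-di-tert-butylphosphino-2',4',6'-triisopropylbiphenyl and K3PO4 in toluene at 100 °C, a known palladium-catalysed diaryl ether synthesis that accepts ortho-disubstituted phenols. It returns to the route at 26. The same F1 would serve with 27 (returning at 28) and with 29 (returning at 30). For step 22, 20 would be converted to 3,4,5-tris(benzyloxy)phenyl triflate F2 and coupled with 31, returning at 33.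

**Step 9.** Both partners carry ortho oxygens, so C–O bond formation at copper may be outrun by reductive loss of iodine from 11 and by oxidative decay of the electron-rich phenoxide of 5 at 90 °C. The fallback turns the aryl partner into the nucleophile and works at room temperature. It sets out from 11. Iodine–magnesium exchange (i-PrMgCl·LiCl, THF, −20 °C), B(OMe)3 and aqueous NH4Cl would give boronic acid F3. Chan–Lam coupling of F3 with 5 (Cu(OAc)2 as divalent copper, pyridine, 4 Å sieves, CH2Cl2, air) returns at 12.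

**Step 12.** During bromine–lithium exchange on a substrate with five benzyl ethers, benzylic deprotonation followed by Wittig rearrangement may compete, or the O-to-C silyl shift may stay incomplete so that protonated or O-silylated material results. The fallback puts silicon in by directed ortho-metalation and sets out from 13, so step 11 is not needed. Isopropyl isocyanate and Et3N would give N-isopropylcarbamate F4. N-Silylation in the flask (TMSOTf, TMEDA), lithiation with n-BuLi and TMEDA at −78 °C at the position flanked by carbamate and benzyloxy group, and quenching with TMSCl would give ortho-silyl carbamate F5. Carbamate cleavage with DBU and Et2NH in MeCN at 40 °C, followed by PhNTf2, returns at 17.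

**Step 23.** Removal of 21 benzyl groups may stall because partly debenzylated material leaves solution, and the free polyphenol may oxidise during isolation. The fallback changes the isolation and sets out from 33. After hydrogenolysis the filtrate would be treated, without contact with air, with Ac2O and pyridine to give henicosaacetate F6. F6 is stable, can be chromatographed, and can be separated from incompletely deprotected material. Acid-catalysed methanolysis (HCl in MeOH, argon, rt) and evaporation return at 34.

## Further compounds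

F1 | step 16 | 3,5-bis(benzyloxy)-4-[3,4,5-tris(benzyloxy)-2-(methoxymethoxy)phenoxy]phenyl trifluoromethanesulfonate | FC(F)(F)S(=O)(=O)Oc1cc(OCc9ccccc9)c(Oc2cc(OCc9ccccc9)c(OCc9ccccc9)c(OCc9ccccc9)c2OCOC)c(OCc9ccccc9)c1
F2 | step 16 | 3,4,5-tris(benzyloxy)phenyl trifluoromethanesulfonate | FC(F)(F)S(=O)(=O)Oc1cc(OCc9ccccc9)c(OCc9ccccc9)c(OCc9ccccc9)c1
F3 | step 9 | [3,4,5-tris(benzyloxy)-2-(methoxymethoxy)phenyl]boronic acid | OB(O)c1cc(OCc9ccccc9)c(OCc9ccccc9)c(OCc9ccccc9)c1OCOC
F4 | step 12 | 3,5-bis(benzyloxy)-4-[3,4,5-tris(benzyloxy)-2-(methoxymethoxy)phenoxy]phenyl N-isopropylcarbamate | CC(C)NC(=O)Oc1cc(OCc9ccccc9)c(Oc2cc(OCc9ccccc9)c(OCc9ccccc9)c(OCc9ccccc9)c2OCOC)c(OCc9ccccc9)c1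
F5 | step 12 | 3,5-bis(benzyloxy)-4-[3,4,5-tris(benzyloxy)-2-(methoxymethoxy)phenoxy]-2-(trimethylsilyl)phenyl N-isopropylcarbamate | CC(C)NC(=O)Oc1cc(OCc9ccccc9)c(Oc2cc(OCc9ccccc9)c(OCc9ccccc9)c(OCc9ccccc9)c2OCOC)c(OCc9ccccc9)c1[Si](C)(C)C
F6 | step 23 | henicosaacetate of the target | CC(=O)Oc1cc(OC(C)=O)c(Oc2cc(OC(C)=O)c(Oc3cc(OC(C)=O)c(OC(C)=O)c(OC(C)=O)c3Oc3cc(OC(C)=O)c(Oc4cc(OC(C)=O)c(OC(C)=O)c(OC(C)=O)c4Oc4cc(OC(C)=O)c(Oc5cc(OC(C)=O)c(OC(C)=O)c(OC(C)=O)c5Oc5cc(OC(C)=O)c(OC(C)=O)c(OC(C)=O)c5)c(OC(C)=O)c4)c(OC(C)=O)c3)c(OC(C)=O)c2)c(OC(C)=O)c1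
A1 | alternative 1 | 5-bromo-1,3-bis(benzyloxy)-2-(methoxymethoxy)benzene | COCOc1c(OCc9ccccc9)cc(Br)cc1OCc9ccccc9
A2 | alternative 1 | 1,3-bis(benzyloxy)-2-(methoxymethoxy)-5-[2,4,6-tris(benzyloxy)phenoxy]benzene | COCOc1c(OCc9ccccc9)cc(Oc2c(OCc9ccccc9)cc(OCc9ccccc9)cc2OCc9ccccc9)cc1OCc9ccccc9
A3 | alternative 2 | 2,6-bis(benzyloxy)-4-fluorobenzaldehyde | O=Cc1c(OCc9ccccc9)cc(F)cc1OCc9ccccc9
A4 | alternative 2 | 2,3,4-tris(benzyloxy)-6-fluorobenzaldehyde | O=Cc1c(F)cc(OCc9ccccc9)c(OCc9ccccc9)c1OCc9ccccc9
A5 | alternative 3 | 5-(allyloxy)-1,3-bis(benzyloxy)-2-(ethynyloxy)benzene | C#COc1c(OCc9ccccc9)cc(OCC=C)cc1OCc9ccccc9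
A6 | alternative 3 | dibenzyl squarate, 3,4-bis(benzyloxy)cyclobut-3-ene-1,2-dione | O=C1C(=O)C(OCc9ccccc9)=C1OCc9ccccc9
A7 | alternative 3 | 4-{[4-(allyloxy)-2,6-bis(benzyloxy)phenoxy]ethynyl}-2,3-bis(benzyloxy)-4-hydroxycyclobut-2-en-1-one | O=C1C(OCc9ccccc9)=C(OCc9ccccc9)C1(O)C#COc1c(OCc9ccccc9)cc(OCC=C)cc1OCc9ccccc9
A8 | alternative 3 | 5-[4-(allyloxy)-2,6-bis(benzyloxy)phenoxy]-2,3-bis(benzyloxy)-1,4-benzoquinone | O=C1C=C(Oc2c(OCc9ccccc9)cc(OCC=C)cc2OCc9ccccc9)C(=O)C(OCc9ccccc9)=C1OCc9ccccc9
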